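**Retrosynthetic overview**
1. The target comes from its hepta-MOM ether by acidic methanolysis in the last step.
2. Key disconnection: the bond from the cyclohexene to the 2,4-dioxygenated phenyl ring, made by nickel-mediated decarboxylative radical arylation of a cyclohexyl N-acyloxyphthalimide; the planar radical is arylated anti to the two cis groups already on the ring.
3. The cyclohexene is the only ring that is built (all four benzene rings are bought as resorcinol or p-cresol). It comes from an enantioselective endo Diels–Alder reaction of the dehydroprenyl chalcone diene with an (E)-aroylacrylic N-acyloxyphthalimide, the ketone steering the regiochemistry.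
4. Diene: resorcinol → resacetophenone → 3-iodide → chalcone → MOM ether → Suzuki dienylation. Dienophile: resorcinol → bis-MOM ether → ortho-lithiation/prenylation → C–H borylation → acyl coupling with fumaryl chloride.

Assumption: the SMILES is taken as written, so the benzoyl ring is 3,5-dihydroxy-4-prenyl (no hydroxyl ortho to the ketone) and the cyclohexene is (1S,5S,6R), with the aroyl group cis to the chalcone aryl group and trans to the 2,4-dihydroxyphenyl group.

**Step 1**
Reactants: 1 resorcinol; 2 acetic acid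
Product: 3 1-(2,4-dihydroxyphenyl)ethan-1-one
Conditions: ZnCl2 (1.5 equiv), AcOH, 140 °C
Reagents that add atoms: none
Why: Nencki reaction (Friedel–Crafts C-acylation with the free acid), which acylates resorcinol ortho to one hydroxyl and para to the other.

**Step 2**
Reactants: 3 1-(2,4-dihydroxyphenyl)ethan-1-one
Product: 4 1-(2,4-dihydroxy-3-iodophenyl)ethan-1-one
Conditions: I2 (0.4 equiv), HIO3 (0.2 equiv), EtOH/H2O, 40 °C
Reagents that add atoms: iodine, II; iodic acid, OI(=O)=O
Why: Electrophilic aromatic iodination in which HIO3 reoxidises iodide so all iodine is used; C3, ortho to both hydroxyl groups, is the most activated position and the minor 5-iodo isomer is removed by crystallisation.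

**Step 3**
Reactants: 5 4-methylphenol (p-cresol)
Product: 6 4-hydroxybenzaldehyde
Conditions: CoCl2 (1 mol%), NaOH (3 equiv), O2 (1 atm), MeOH, 60 °C; then aq. HCl
Reagents that add atoms: dioxygen, O=O
Why: Cobalt-catalysed aerobic benzylic oxidation of the phenoxide through its quinone methide, which stops at the aldehyde because the product phenoxide is deactivated.

**Step 4**
Reactants: 4 1-(2,4-dihydroxy-3-iodophenyl)ethan-1-one; 6 4-hydroxybenzaldehyde
Product: 7 (2E)-1-(2,4-dihydroxy-3-iodophenyl)-3-(4-hydroxyphenyl)prop-2-en-1-one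
Conditions: KOH (60% aq.), EtOH, 25 °C, 72 h; then aq. HCl
Reagents that add atoms: none
Why: Claisen–Schmidt aldol condensation of the methyl ketone with the non-enolisable aldehyde; the conjugated E-enone is the thermodynamic product.

**Step 5**
Reactants: 7 (2E)-1-(2,4-dihydroxy-3-iodophenyl)-3-(4-hydroxyphenyl)prop-2-en-1-one
Product: 8 (2E)-1-[3-iodo-2,4-bis(methoxymethoxy)phenyl]-3-[4-(methoxymethoxy)phenyl]prop-2-en-1-one
Conditions: NaH (3.6 equiv), MOMCl (3.6 equiv), DMF, 0 °C → rt
Reagents that add atoms: chloromethyl methyl ether, COCCl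
Why: O-alkylation of the three phenoxides (NaH is needed for the chelated hydroxyl); the fast reaction with MOMCl at 0 °C outruns flavanone ring closure.

**Step 6**
Reactants: 8 (2E)-1-[3-iodo-2,4-bis(methoxymethoxy)phenyl]-3-[4-(methoxymethoxy)phenyl]prop-2-en-1-one; 9 2-methylbut-1-en-3-yne
Product: 11 (2E)-1-{2,4-bis(methoxymethoxy)-3-[(1E)-3-methylbuta-1,3-dien-1-yl]phenyl}-3-[4-(methoxymethoxy)phenyl]prop-2-en-1-one, via dienylboronate 10 (not isolated)
Conditions: 9 (1.5 equiv), pinacolborane, Cp2Zr(H)Cl (5 mol%), Et3N (10 mol%), 60 °C, sealed tube; then 8, Pd(OAc)2 (5 mol%), SPhos (10 mol%), K3PO4, THF/H2O, 60 °C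
Reagents that add atoms: none
Why: Zirconium-catalysed syn-hydroboration of the terminal alkyne gives the E-dienylboronate, and Suzuki–Miyaura coupling (SPhos for the di-ortho-substituted iodide) transfers it with retention of the E geometry.

**Step 7**
Reactants: 1 resorcinol
Product: 12 1,3-bis(methoxymethoxy)benzene
Conditions: NaH (2.4 equiv), MOMCl (2.4 equiv), DMF, 0 °C → rt
Reagents that add atoms: chloromethyl methyl ether, COCCl
Why: Standard O-alkylation of both phenoxides; the MOM groups later direct lithiation and come off together at the end.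

**Step 8**
Reactants: 12 1,3-bis(methoxymethoxy)benzene
Product: 13 1-iodo-2,4-bis(methoxymethoxy)benzene
Conditions: N-iodosuccinimide (1.05 equiv), MeCN, rt, dark
Reagents that add atoms: N-iodosuccinimide, O=C1CCC(=O)N1I
Why: Electrophilic aromatic iodination at C4, para to one alkoxy group and ortho to the other; C2 is blocked by its two flanking groups.

**Step 9**
Reactants: 12 1,3-bis(methoxymethoxy)benzene; 14 1-bromo-3-methylbut-2-ene (prenyl bromide)
Product: 16 1,3-bis(methoxymethoxy)-2-(3-methylbut-2-en-1-yl)benzene, via aryllithium 15 (not isolated)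
Conditions: n-BuLi (1.1 equiv), THF, 0 °C; CuBr·SMe2 (10 mol%), then 14, −78 °C → rt
Reagents that add atoms: none
Why: Directed ortho-metalation, in which the two MOM ethers cooperate to lithiate C2, followed by copper-catalysed SN2 allylation that keeps the prenyl group linear.

**Step 10**
Reactants: 16 1,3-bis(methoxymethoxy)-2-(3-methylbut-2-en-1-yl)benzene
Product: 17 2-[3,5-bis(methoxymethoxy)-4-(3-methylbut-2-en-1-yl)phenyl]-4,4,5,5-tetramethyl-1,3,2-dioxaborolane
Conditions: [Ir(OMe)(cod)]2 (1.5 mol%), 4,4′-di-tert-butyl-2,2′-bipyridine (3 mol%), B2pin2 (1.0 equiv), THF, 60 °C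
Reagents that add atoms: bis(pinacolato)diboron, CC1(C)OB(OC1(C)C)B1OC(C)(C)C(C)(C)O1
Why: Sterically controlled iridium-catalysed aromatic C–H borylation; C5 is the only ring C–H without an ortho substituent, and the trisubstituted prenyl alkene is too hindered to be hydroborated.

**Step 11**
Reactants: 17 2-[3,5-bis(methoxymethoxy)-4-(3-methylbut-2-en-1-yl)phenyl]-4,4,5,5-tetramethyl-1,3,2-dioxaborolane; 18 (2E)-but-2-enedioyl dichloride (fumaryl chloride)
Product: 20 1,3-dioxoisoindolin-2-yl (2E)-4-[3,5-bis(methoxymethoxy)-4-(3-methylbut-2-en-1-yl)phenyl]-4-oxobut-2-enoate, via acid chloride 19 (not isolated)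
Conditions: 18 (3 equiv), Pd(PPh3)4 (5 mol%), Cs2CO3, toluene, 80 °C; excess 18 distilled off; then N-hydroxyphthalimide, CH2Cl2, 0 °C → rt
Reagents that add atoms: N-hydroxyphthalimide, O=C1c2ccccc2C(=O)N1O
Why: Anhydrous acyl Suzuki–Miyaura coupling (oxidative addition into one C(acyl)–Cl bond, then transmetalation from boron) with excess diacid chloride gives the mono-ketone, whose remaining acid chloride is esterified to the redox-active ester with the E-alkene untouched.

**Step 12**
Reactants: 11 (2E)-1-{2,4-bis(methoxymethoxy)-3-[(1E)-3-methylbuta-1,3-dien-1-yl]phenyl}-3-[4-(methoxymethoxy)phenyl]prop-2-en-1-one; 20 1,3-dioxoisoindolin-2-yl (2E)-4-[3,5-bis(methoxymethoxy)-4-(3-methylbut-2-en-1-yl)phenyl]-4-oxobut-2-enoate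
Product: 21 1,3-dioxoisoindolin-2-yl (1S,5S,6S)-6-[3,5-bis(methoxymethoxy)-4-(3-methylbut-2-en-1-yl)benzoyl]-5-{2,6-bis(methoxymethoxy)-3-[(2E)-3-[4-(methoxymethoxy)phenyl]prop-2-enoyl]phenyl}-3-methylcyclohex-3-ene-1-carboxylate
Conditions: 1-(2-methylphenyl)-3,3-diphenyltetrahydro-1H,3H-pyrrolo[1,2-c][1,3,2]oxazaborole (20 mol%, the enantiomer that delivers (1S,5S,6S)-21), HNTf2 (18 mol%), CH2Cl2, −78 → −40 °C
Reagents that add atoms: none
Why: Proposed new method: an oxazaborolidinium-catalysed Diels–Alder reaction (closest known type: the same chiral boron cations with fumarates, acrylates, enones and quinones) applied to a keto active ester, in which the boron binds the more basic aryl-ketone oxygen with the vinylic α-C–H held against the catalyst oxygen, so that the terminal CH2 of the diene bonds to the carbon β to the ketone (C1), the complexed ketone sits endo and ends cis to the diene aryl group (C6/C5 cis), the E-alkene gives C6/C1 trans, and the catalyst of the appropriate hand is predicted to expose the Si face of the ketone α-carbon, giving (1S,5S,6S).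

**Step 13**
Reactants: 21 the (1S,5S,6S) redox-active ester described in step 12; 13 1-iodo-2,4-bis(methoxymethoxy)benzene
Product: 22 (2E)-1-{3-[(1S,5S,6R)-6-[3,5-bis(methoxymethoxy)-4-(3-methylbut-2-en-1-yl)benzoyl]-5-[2,4-bis(methoxymethoxy)phenyl]-3-methylcyclohex-2-en-1-yl]-2,4-bis(methoxymethoxy)phenyl}-3-[4-(methoxymethoxy)phenyl]prop-2-en-1-one
Conditions: NiBr2(dme) (10 mol%), 4,4′-di-tert-butyl-2,2′-bipyridine (10 mol%), Zn dust (2 equiv), 13 (1.5 equiv), DMA, rt
Reagents that add atoms: none
Why: Nickel-catalysed decarboxylative cross-electrophile coupling, in which electron transfer to the phthalimide ester releases CO2 and a planar secondary cyclohexyl radical at the former ester carbon, and the aryl–nickel species from 13 captures it on the face opposite the aroyl group on the adjacent carbon and the cis, pseudoaxial aryl group one carbon further, so the new aryl group ends trans to both (the 5S centre).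

**Step 14**
Reactants: 22 the hepta-MOM ether described in step 13
Product: 23 (2E)-1-{3-[(1S,5S,6R)-6-[3,5-dihydroxy-4-(3-methylbut-2-en-1-yl)benzoyl]-5-(2,4-dihydroxyphenyl)-3-methylcyclohex-2-en-1-yl]-2,4-dihydroxyphenyl}-3-(4-hydroxyphenyl)prop-2-en-1-one
Conditions: 3 M HCl (aq.), MeOH/THF, 40 °C
Reagents that add atoms: none
Why: Acid-catalysed acetal exchange with methanol removes all seven MOM groups under conditions routinely survived by prenyl groups and hydroxychalcones, and no stereocentre is touched.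

**Compound list**
1 | resorcinol | Oc1cccc(O)c1 | starting material
2 | acetic acid | CC(=O)O | starting material
3 | 1-(2,4-dihydroxyphenyl)ethan-1-one | CC(=O)c1ccc(O)cc1O | intermediate
4 | 1-(2,4-dihydroxy-3-iodophenyl)ethan-1-one | CC(=O)c1ccc(O)c(I)c1O | intermediate
5 | 4-methylphenol | Cc1ccc(O)cc1 | starting material
6 | 4-hydroxybenzaldehyde | O=Cc1ccc(O)cc1 | intermediate
7 | (2E)-1-(2,4-dihydroxy-3-iodophenyl)-3-(4-hydroxyphenyl)prop-2-en-1-one | O=C(/C=C/c1ccc(O)cc1)c1ccc(O)c(I)c1O | intermediate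
8 | (2E)-1-[3-iodo-2,4-bis(methoxymethoxy)phenyl]-3-[4-(methoxymethoxy)phenyl]prop-2-en-1-one | COCOc1ccc(/C=C/C(=O)c2ccc(OCOC)c(I)c2OCOC)cc1 | intermediate
9 | 2-methylbut-1-en-3-yne | C=C(C)C#C | starting material
10 | 4,4,5,5-tetramethyl-2-[(1E)-3-methylbuta-1,3-dien-1-yl]-1,3,2-dioxaborolane | C=C(C)/C=C/B1OC(C)(C)C(C)(C)O1 | intermediate
11 | (2E)-1-{2,4-bis(methoxymethoxy)-3-[(1E)-3-methylbuta-1,3-dien-1-yl]phenyl}-3-[4-(methoxymethoxy)phenyl]prop-2-en-1-one | COCOc1ccc(/C=C/C(=O)c2ccc(OCOC)c(/C=C/C(C)=C)c2OCOC)cc1 | intermediate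
12 | 1,3-bis(methoxymethoxy)benzene | COCOc1cccc(OCOC)c1 | intermediate
13 | 1-iodo-2,4-bis(methoxymethoxy)benzene | COCOc1ccc(I)c(OCOC)c1 | intermediate
14 | 1-bromo-3-methylbut-2-ene | CC(C)=CCBr | starting material
15 | [2,6-bis(methoxymethoxy)phenyl]lithium | COCOc1cccc(OCOC)c1[Li] | intermediate
16 | 1,3-bis(methoxymethoxy)-2-(3-methylbut-2-en-1-yl)benzene | COCOc1cccc(OCOC)c1CC=C(C)C | intermediate
17 | 2-[3,5-bis(methoxymethoxy)-4-(3-methylbut-2-en-1-yl)phenyl]-4,4,5,5-tetramethyl-1,3,2-dioxaborolane | COCOc1cc(B2OC(C)(C)C(C)(C)O2)cc(OCOC)c1CC=C(C)C | intermediate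
18 | (2E)-but-2-enedioyl dichloride | O=C(Cl)/C=C/C(=O)Cl | starting material
19 | (2E)-4-[3,5-bis(methoxymethoxy)-4-(3-methylbut-2-en-1-yl)phenyl]-4-oxobut-2-enoyl chloride | COCOc1cc(C(=O)/C=C/C(=O)Cl)cc(OCOC)c1CC=C(C)C | intermediate
20 | 1,3-dioxoisoindolin-2-yl (2E)-4-[3,5-bis(methoxymethoxy)-4-(3-methylbut-2-en-1-yl)phenyl]-4-oxobut-2-enoate | COCOc1cc(C(=O)/C=C/C(=O)ON2C(=O)c3ccccc3C2=O)cc(OCOC)c1CC=C(C)C | intermediate
21 | 1,3-dioxoisoindolin-2-yl (1S,5S,6S)-6-[3,5-bis(methoxymethoxy)-4-(3-methylbut-2-en-1-yl)benzoyl]-5-{2,6-bis(methoxymethoxy)-3-[(2E)-3-[4-(methoxymethoxy)phenyl]prop-2-enoyl]phenyl}-3-methylcyclohex-3-ene-1-carboxylate | CC(C)=CCc1c(OCOC)cc(C(=O)[C@H]2[C@@H](c3c(OCOC)ccc(C(=O)/C=C/c4ccc(OCOC)cc4)c3OCOC)C=C(C)C[C@@H]2C(=O)ON2C(=O)c3ccccc3C2=O)cc1OCOC | intermediate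
22 | (2E)-1-{3-[(1S,5S,6R)-6-[3,5-bis(methoxymethoxy)-4-(3-methylbut-2-en-1-yl)benzoyl]-5-[2,4-bis(methoxymethoxy)phenyl]-3-methylcyclohex-2-en-1-yl]-2,4-bis(methoxymethoxy)phenyl}-3-[4-(methoxymethoxy)phenyl]prop-2-en-1-one | CC(C)=CCc1c(OCOC)cc(C(=O)[C@H]2[C@@H](c3c(OCOC)ccc(C(=O)/C=C/c4ccc(OCOC)cc4)c3OCOC)C=C(C)C[C@@H]2c2ccc(OCOC)cc2OCOC)cc1OCOC | intermediate
23 | (2E)-1-{3-[(1S,5S,6R)-6-[3,5-dihydroxy-4-(3-methylbut-2-en-1-yl)benzoyl]-5-(2,4-dihydroxyphenyl)-3-methylcyclohex-2-en-1-yl]-2,4-dihydroxyphenyl}-3-(4-hydroxyphenyl)prop-2-en-1-one | CC(C)=CCc1c(O)cc(C(=O)[C@H]2[C@@H](c3c(O)ccc(C(=O)/C=C/c4ccc(O)cc4)c3O)C=C(C)C[C@@H]2c2ccc(O)cc2O)cc1O | target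

**Step count and risks**
Total step count: 14. Longest linear sequence: 8 steps (steps 1, 2, 4, 5, 6, 12, 13, 14).

The three steps most likely to fail are 11, 12 and 13.

Step 11 (acyl coupling of a pinacol boronate with a diacid chloride; risk of slow transmetalation and double coupling). The fallback sets out from 17 and comes back at 20. Palladium-catalysed acylation of 17 with acetic anhydride (Pd(OAc)2, tris(4-methoxyphenyl)phosphine, THF/H2O, 60 °C) gives 1-[3,5-bis(methoxymethoxy)-4-(3-methylbut-2-en-1-yl)phenyl]ethan-1-one F1. Aldol condensation of F1 with glyoxylic acid (KOH, MeOH/H2O, then NaH2PO4) gives (2E)-4-[3,5-bis(methoxymethoxy)-4-(3-methylbut-2-en-1-yl)phenyl]-4-oxobut-2-enoic acid F2. Esterification with N-hydroxyphthalimide and N,N′-diisopropylcarbodiimide (cat. DMAP, CH2Cl2) gives 20. The four-carbon unit is thus built stepwise as C2 + C2 instead of being coupled in one piece.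

Step 12 (asymmetric Diels–Alder; the cationic boron catalyst may be tied up by the many Lewis-basic sites, and the catalyst enantiomer that delivers 21 has to be fixed in a first screen). The fallback sets out from 11 and 19 and comes back at 21. Quenching 19 with water instead of N-hydroxyphthalimide gives the acid F2. Uncatalysed Diels–Alder reaction of 11 with F2 (toluene, 110 °C) gives the racemic endo acid. This is resolved by crystallisation as its 1-phenylethylammonium salt F4 (with the amine enantiomer whose salt with the required acid crystallises better, both to be tried); acidification then releases (1S,5S,6S)-6-[3,5-bis(methoxymethoxy)-4-(3-methylbut-2-en-1-yl)benzoyl]-5-{2,6-bis(methoxymethoxy)-3-[(2E)-3-[4-(methoxymethoxy)phenyl]prop-2-enoyl]phenyl}-3-methylcyclohex-3-ene-1-carboxylic acid F3. Esterification with N-hydroxyphthalimide and N,N′-diisopropylcarbodiimide gives 21. Absolute configuration then comes from a classical resolution instead of from catalysis.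

Step 13 (key radical arylation; the ortho-substituted aryl iodide may be sluggish under reductive conditions and the chalcone enone may be reduced by zinc and low-valent nickel). The fallback sets out from 13 and 21 and comes back at 22. Iodine–magnesium exchange on 13 (i-PrMgCl·LiCl, THF, −20 °C) and transmetalation with ZnCl2 give [2,4-bis(methoxymethoxy)phenyl]zinc chloride F5. F5 is coupled with 21 in a redox-neutral decarboxylative Negishi-type radical coupling (NiCl2(dme) 20 mol%, 4,4′-di-tert-butyl-2,2′-bipyridine 40 mol%, THF/DMF, rt). The radical at the ester carbon and its anti capture are the same, but the aryl group now arrives as a nucleophile and no metal reductant is present.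

**Further compounds**
F1 | step 11 | 1-[3,5-bis(methoxymethoxy)-4-(3-methylbut-2-en-1-yl)phenyl]ethan-1-one | CC(=O)c1cc(OCOC)c(CC=C(C)C)c(OCOC)c1
F2 | step 11 | (2E)-4-[3,5-bis(methoxymethoxy)-4-(3-methylbut-2-en-1-yl)phenyl]-4-oxobut-2-enoic acid | COCOc1cc(C(=O)/C=C/C(=O)O)cc(OCOC)c1CC=C(C)C
F3 | step 12 | (1S,5S,6S)-6-[3,5-bis(methoxymethoxy)-4-(3-methylbut-2-en-1-yl)benzoyl]-5-{2,6-bis(methoxymethoxy)-3-[(2E)-3-[4-(methoxymethoxy)phenyl]prop-2-enoyl]phenyl}-3-methylcyclohex-3-ene-1-carboxylic acid | CC(C)=CCc1c(OCOC)cc(C(=O)[C@H]2[C@@H](c3c(OCOC)ccc(C(=O)/C=C/c4ccc(OCOC)cc4)c3OCOC)C=C(C)C[C@@H]2C(=O)O)cc1OCOC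
F4 | step 12 | 1-phenylethylammonium salt of F3 (hand of the amine not drawn) | CC(C)=CCc1c(OCOC)cc(C(=O)[C@H]2[C@@H](c3c(OCOC)ccc(C(=O)/C=C/c4ccc(OCOC)cc4)c3OCOC)C=C(C)C[C@@H]2C(=O)[O-])cc1OCOC.CC([NH3+])c1ccccc1
F5 | step 13 | [2,4-bis(methoxymethoxy)phenyl]zinc chloride | COCOc1ccc([Zn]Cl)c(OCOC)c1
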